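J splits three ways in these closed flasks, and I ask which of two new flasks ends with the larger share of D.

| setting | noon | midnight | Monday's | Saturday's |
|---|---|---|---|---|
| J | 0.013 M | 0.079 M | 0.012 M | 0.050 M |
| temperature | 105 °C | 120 °C | 130 °C | 110 °C |
| remark | run made earlier | run made earlier |  |  |
| time |  |  | 1.0 h | 1.0 h |

- noon (time / min: D / %, Q / %): 5.00: 18.2, 74.8; 10.0: 18.8, 79.3; 15.0: 19.1, 79.7; 30.0: 19.0, 79.3; 60.0: 19.7, 79.3
- midnight (time / min: D / %, Q / %): 3.00: 24.4, 70.3; 10.0: 23.8, 70.3; 20.0: 23.9, 70.9; 25.0: 24.4, 71.2; 40.0: 24.8, 70.3

(standard deviation of a reading: 0.3 percentage points)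

- the winner by share of D in all that became D or Q; "neither" if no more than 2 percentage points parts them (Monday's / Saturday's / neither)
- share of D in all that became D or Q, Monday's
- share of D in all that became D or Q, Saturday's

- a species is counted by the J in it: one Z counts as two
- what was read earlier has a scatter of 0.3 percentage points, one standard deviation
- reactions considered so far: J -> Q; J -> D; 2 J -> Z

I start from the end state. The noon readings stand still from 10.0 min. Monday's and Saturday's run 1.0 h, longer than that, and both are hotter than noon, so I take both as finished. The share then hangs on one ratio, c_D/c_Q, the selectivity factor. J → D and J → Q are both first order, so they see the same c_J at each moment, and the ratio stays that of their rate constants, whatever Z takes.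

The noon plateau gives 0.243 and the midnight one 0.344. From these I read ΔE = 28.7 kJ/mol, the excess of D's activation energy over Q's. Stepping from midnight, ΔE gives ratios of 0.427 for Monday's and 0.273 for Saturday's. Those are shares of 29.9% and 21.5%, so I commit to Monday's, ahead by more than the margin.

One link is weak. Noon and midnight changed c_J and temperature together, and a ratio that followed c_J puts Monday's beside noon and turns the order. But the noon flask tests this by itself, since c_J falls within the run. What formed before 5.00 min stands at 0.243. What formed after it stands at 0.230, a rough figure given the scatter of 0.3 percentage points. The ratio shows no collapse as c_J drops, so I keep ΔE.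

The forecast, from the same runs and close to mine, names Monday's, with 30% against 21.4%, holding that “D/Q depends only on temperature”. The flasks give Monday's, with 29.3% for Monday's and 21.4% for Saturday's.

    J → Q (k = 0.0110 /s, Ea = 97.0 kJ/mol)
    J → D (k = 0.00300 /s, Ea = 124 kJ/mol)
    2 J → Z (k = 0.0120 /M/s, Ea = 71.0 kJ/mol)
    (constants at 110 °C)

In Monday's flask the steps to Q and to D have half their turnover up to 1.0 h behind them by 0.163 min, and at 0.500 h J stands at 0%, with D at 29.2% and Q at 70.2%. At 10.0 h Monday's flask still holds D at 29.2%. Monday's 29.3% is a ratio of 0.415, and ΔE carries it to 0.565 at 145 °C, a share of 36.1%. The flask like Monday's kept at 145 °C gives 35.7%, with Z at 0.423%.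

(All runs were generated by integration with made-up constants, and the scatter is random.)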